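Assumption: the target has no stereocentre, so there is no enantiomer to select; the one stereocentre that appears in transit (C2 of 10 and 11) is racemic and is erased in step 5.

**Retrosynthetic overview**
1. Ester C–O: target ⇒ hexacosanoic acid + 2-phenylethanol. The phenyl ring is bought; no ring is formed in the route.
2. C5 methylene ⇒ 5-oxohexacosanoic acid (Wolff–Kishner); the ketone marks the former carbonyl of a C22 acyl unit.
3. C3–C4 bond (key C–C bond) ⇒ Michael addition of tert-butyl 3-oxotetracosanoate to tert-butyl acrylate, then ester cleavage and decarboxylation.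
4. C4–C5 bond ⇒ Claisen-type C-acylation of Meldrum's acid with docosanoyl chloride from cheap behenic acid (C22 + C1 + C3 = C26).

**Route**

Step 1
Reactants: 1 docosanoic acid (behenic acid); 2 thionyl chloride
Product: 3 docosanoyl chloride
Conditions: SOCl2 (1.5 equiv), cat. DMF, toluene, 70 °C, 2 h; evaporate
Reagents that add atoms: thionyl chloride, O=S(Cl)Cl
Why: Acyl chloride formation through the chlorosulfite (Vilsmeier-catalysed) is clean for a saturated fatty acid with no other functional group; no stereocentre is involved.

Step 2
Reactants: 3 docosanoyl chloride; 4 Meldrum's acid (2,2-dimethyl-1,3-dioxane-4,6-dione)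
Product: 5 5-(1-hydroxydocosylidene)-2,2-dimethyl-1,3-dioxane-4,6-dione (acyl Meldrum's acid, enol form)
Conditions: pyridine (2.2 equiv), CH2Cl2, 0 °C → rt, 3 h; 1 M HCl wash; crude used directly
Reagents that add atoms: Meldrum's acid, CC1(C)OC(=O)CC(=O)O1
Why: Claisen-type C-acylation of the very acidic Meldrum's acid methylene (Oikawa–Yonemitsu) gives the stable enolised acyl derivative; no stereocentre is formed.

Step 3
Reactants: 5 acyl Meldrum's acid; 6 tert-butanol
Product: 8 tert-butyl 3-oxotetracosanoate, via docosanoylketene 7 (not isolated)
Conditions: t-BuOH (5 equiv), toluene, 90 °C, 4 h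
Reagents that add atoms: tert-butanol, CC(C)(C)O
Why: Thermal cycloreversion of the acyl Meldrum's acid expels acetone and CO2 to give an acylketene, which tert-butanol traps as the β-keto ester (acylketene alcoholysis); no stereocentre is formed.

Step 4
Reactants: 8 tert-butyl 3-oxotetracosanoate; 9 tert-butyl acrylate
Product: 10 di-tert-butyl 2-docosanoylpentanedioate (racemic)
Conditions: t-BuOK (10 mol%), THF/t-BuOH 4:1, 25–35 °C, slow addition of 9 (1.05 equiv)
Reagents that add atoms: tert-butyl acrylate, C=CC(=O)OC(C)(C)C
Why: Michael addition of the stabilised β-keto ester enolate to the acrylate under catalytic alkoxide, with the bulky tert-butyl esters disfavouring a second addition; the new C2 stereocentre is racemic and is removed in step 5.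

Step 5
Reactants: 10 di-tert-butyl 2-docosanoylpentanedioate
Product: 12 5-oxohexacosanoic acid, via 2-docosanoylpentanedioic acid 11 (not isolated)
Conditions: TFA/CH2Cl2 1:1, rt, 3 h; evaporate; toluene, 110 °C, 2 h
Reagents that add atoms: none
Why: Acidolysis of both tert-butyl esters (loss of isobutene) followed by thermal decarboxylation of the β-keto acid through its six-membered transition state gives the δ-keto acid without retro-Claisen cleavage; the racemic centre becomes CH2.

Step 6
Reactants: 12 5-oxohexacosanoic acid; 13 hydrazine (as monohydrate)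
Product: 15 hexacosanoic acid, via 5-hydrazinylidenehexacosanoic acid 14 (not isolated)
Conditions: N2H4·H2O (4 equiv), KOH (4 equiv), diethylene glycol, 130 °C, 2 h; distil to 200 °C, 4 h; then aq. HCl; recrystallise (acetone)
Reagents that add atoms: none
Why: Wolff–Kishner reduction (Huang–Minlon modification) converts the ketone to CH2 through its hydrazone while the carboxylate is inert; no stereocentre is involved.

Step 7
Reactants: 15 hexacosanoic acid; 16 2-phenylethanol
Product: 17 phenylethyl n-hexacosanoate (2-phenylethyl hexacosanoate, target)
Conditions: 16 (2 equiv), TsOH·H2O (5 mol%), toluene, Dean–Stark reflux, 12 h; NaHCO3 wash; recrystallise (acetone/EtOH)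
Reagents that add atoms: 2-phenylethanol, OCCc1ccccc1
Why: Fischer esterification of an unhindered acid with a primary alcohol is driven to completion by azeotropic removal of water; the target has no stereocentre.

**Compound list**
1 | docosanoic acid (behenic acid) | CCCCCCCCCCCCCCCCCCCCCC(=O)O | starting material
2 | thionyl chloride | O=S(Cl)Cl | starting material
3 | docosanoyl chloride | CCCCCCCCCCCCCCCCCCCCCC(=O)Cl | intermediate
4 | Meldrum's acid (2,2-dimethyl-1,3-dioxane-4,6-dione) | CC1(C)OC(=O)CC(=O)O1 | starting material
5 | 5-(1-hydroxydocosylidene)-2,2-dimethyl-1,3-dioxane-4,6-dione | CCCCCCCCCCCCCCCCCCCCCC(O)=C1C(=O)OC(C)(C)OC1=O | intermediate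
6 | tert-butanol | CC(C)(C)O | starting material
7 | docosanoylketene (3-oxotetracos-1-en-1-one) | CCCCCCCCCCCCCCCCCCCCCC(=O)C=C=O | intermediate (not isolated)
8 | tert-butyl 3-oxotetracosanoate | CCCCCCCCCCCCCCCCCCCCCC(=O)CC(=O)OC(C)(C)C | intermediate
9 | tert-butyl acrylate | C=CC(=O)OC(C)(C)C | starting material
10 | di-tert-butyl 2-docosanoylpentanedioate (racemic) | CCCCCCCCCCCCCCCCCCCCCC(=O)C(CCC(=O)OC(C)(C)C)C(=O)OC(C)(C)C | intermediate
11 | 2-docosanoylpentanedioic acid (racemic) | CCCCCCCCCCCCCCCCCCCCCC(=O)C(CCC(=O)O)C(=O)O | intermediate (not isolated)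
12 | 5-oxohexacosanoic acid | CCCCCCCCCCCCCCCCCCCCCC(=O)CCCC(=O)O | intermediate
13 | hydrazine (used as monohydrate) | NN | starting material
14 | 5-hydrazinylidenehexacosanoic acid (hydrazone, present as its potassium salt) | CCCCCCCCCCCCCCCCCCCCCC(=NN)CCCC(=O)O | intermediate (not isolated)
15 | hexacosanoic acid | CCCCCCCCCCCCCCCCCCCCCCCCCC(=O)O | intermediate
16 | 2-phenylethanol | OCCc1ccccc1 | starting material
17 | phenylethyl n-hexacosanoate | CCCCCCCCCCCCCCCCCCCCCCCCCC(=O)OCCc1ccccc1 | target

**Summary**
Total steps: 7. Longest linear sequence: 7 (from docosanoic acid 1).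

**Steps most likely to fail, with fallbacks**

Step 3 (trapping of the acylketene by the hindered tert-butanol; competing ketene dimerisation or decarboxylation to the methyl ketone if wet). The fallback sets out from docosanoic acid 1 and replaces the Meldrum's acid route by a decarboxylative malonate half-ester acylation (Masamune–Brooks). Acid 1 is activated with carbonyldiimidazole in THF at rt to give 1-(1H-imidazol-1-yl)docosan-1-one F1. F1 is then treated with potassium mono-tert-butyl malonate, MgCl2 and Et3N in THF/MeCN at rt to 40 °C, and acidic work-up with loss of CO2 delivers tert-butyl 3-oxotetracosanoate. The fallback comes back to the route at compound 8.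

Step 4 (double Michael addition, or sluggish reaction of the waxy substrate). The fallback sets out from docosanoyl chloride 3 and abandons the enolate chemistry for a Negishi-type acylation. Chloride 3 is coupled with commercial (4-ethoxy-4-oxobutyl)zinc bromide under Pd(PPh3)4 catalysis in THF at 0 °C to rt to give ethyl 5-oxohexacosanoate F2. F2 is saponified with LiOH in THF/water at 40 °C and acidified. The fallback comes back to the route at compound 12 and also bypasses step 5.

Step 6 (incomplete reduction or foaming of the soap at 200 °C). The fallback sets out from 5-oxohexacosanoic acid 12 and replaces the hydrazone route by thioacetal desulfurisation (Mozingo). Acid 12 is condensed with 1,2-ethanedithiol and BF3·OEt2 in CH2Cl2 to give 4-(2-henicosyl-1,3-dithiolan-2-yl)butanoic acid F3. F3 is desulfurised with Raney nickel in refluxing ethanol. The fallback comes back to the route at compound 15.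

**Further compounds**
F1 | step 3 | 1-(1H-imidazol-1-yl)docosan-1-one | CCCCCCCCCCCCCCCCCCCCCC(=O)n1ccnc1
F2 | step 4 | ethyl 5-oxohexacosanoate | CCCCCCCCCCCCCCCCCCCCCC(=O)CCCC(=O)OCC
F3 | step 6 | 4-(2-henicosyl-1,3-dithiolan-2-yl)butanoic acid | CCCCCCCCCCCCCCCCCCCCCC1(CCCC(=O)O)SCCS1
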